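The oxane is traced back to a furan: ring carbons C3–C6 are the four furan carbons, C2 is the carbon of a 2-furyl carbinol and O1 is its hydroxyl oxygen. One oxidative ring expansion (step 4) converts the (S)-furyl carbinol 4, whose C2 arm is a two-carbon chain ending in a silyl ether, into pyranone 7, making the O1–C6 bond and the six-membered ring with C2 untouched. The remaining enone relays C2 to C5 (trans 1,2-reduction, then suprafacial Claisen shift); the C5 arm is then coupled with a separately made (R)-configured (E)-vinyl iodide, and the C2 arm is oxidised and methylenated to the acrylic acid.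

Key step: step 4

Remarks on the chemistry (one line each):
- Ring numbering throughout: O1, C2 (acrylic acid carbon), C3, C4, C5 (chain carbon), C6; TBSO = tert-butyldimethylsilyloxy.
- Structure check: the target is the trans-2,5-disubstituted oxane (2R,5S) with a (3E) alkene and a (7R) carbinol in the chain; the (S) descriptor of 4 and 7 corresponds to 2R in the target because the arm outranks C3 only once the ring is saturated, so the key-step pair needs no correction.
- Descriptor changes at the ring carbons along the route (for example R in 13–15, S from 29 on at C5) come from CIP ranking only; the geometry set in steps 6 and 7 is unchanged.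
- The arm stays a primary TBS ether so that it can later be removed selectively beside a secondary TBS ether; the lactol reduction is therefore run cold and anhydrous.
- Pent-4-ynal (19) is taken as a commercial aldehyde, distilled before use.

Step 1
Reactants: 1 ethyl 3-(furan-2-yl)-3-oxopropanoate
Product: 2 ethyl (3S)-3-(furan-2-yl)-3-hydroxypropanoate
Conditions: RuCl[(S,S)-TsDPEN](p-cymene) (1 mol %), HCO2H/Et3N (5:2), 25 °C
Reagents that add atoms: none
Why: Noyori asymmetric transfer hydrogenation of a heteroaryl ketone, in which the (S,S)-diamine complex should deliver hydride to the face that places the furan against the arene ligand and so give the (S)-carbinol, the furan ring and the ester being inert to formate.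

Step 2
Reactants: 2 ethyl (3S)-3-(furan-2-yl)-3-hydroxypropanoate
Product: 3 (1S)-1-(furan-2-yl)propane-1,3-diol
Conditions: LiAlH4, THF, 0 °C
Reagents that add atoms: none
Why: Aluminium hydride reduction of the ester to the primary alcohol, which breaks no bond at the carbinol carbon and so retains its configuration.

Step 3
Reactants: 3 (1S)-1-(furan-2-yl)propane-1,3-diol
Product: 4 (1S)-3-(TBSO)-1-(furan-2-yl)propan-1-ol
Conditions: TBSCl (1.05 equiv), imidazole, CH2Cl2, 0 °C
Reagents that add atoms: tert-butyldimethylsilyl chloride, CC(C)(C)[Si](C)(C)Cl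
Why: Kinetically selective silylation of the unhindered primary hydroxyl over the secondary furyl carbinol with one equivalent of silyl chloride in the cold.

Step 4
Reactants: 4 (1S)-3-(TBSO)-1-(furan-2-yl)propan-1-ol
Product: 7 (2S)-2-[2-(TBSO)ethyl]-6-hydroxy-2H-pyran-3(6H)-one (C6 anomers), via bromohydroxy-dihydrofuran adduct 5 (not isolated), via open-chain Z-enedione 6 (not isolated)
Conditions: NBS (1.05 equiv), NaHCO3, NaOAc, THF/H2O (4:1), 0 °C
Reagents that add atoms: water, O
Why: Achmatowicz rearrangement: bromonium transfer from NBS to the free α-position of the furan and capture by water give adduct 5, which opens with loss of bromide to the (Z)-enedione 6. The carbinol hydroxyl then adds to the aldehyde carbonyl in a 6-exo-trig hemiacetalisation, which forms the O1–C6 bond and closes the oxane ring as the pyranone. The closest known reaction type is the oxidative ring expansion of 2-furyl carbinols with NBS or a peracid. The only new stereocentre is the anomeric C6, which forms without control and is removed in step 5, while C2 has no bond broken and keeps its (S) configuration. The step needs chemoselective oxidation of the furan over the secondary alcohol and the silyl ether, which the much higher nucleophilicity of the furan toward buffered NBS at 0 °C should secure, and the ring size is fixed because only the carbinol oxygen can reach the aldehyde carbon.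

Step 5
Reactants: 7 (2S)-2-[2-(TBSO)ethyl]-6-hydroxy-2H-pyran-3(6H)-one
Product: 8 (2S)-2-[2-(TBSO)ethyl]-2H-pyran-3(6H)-one
Conditions: Et3SiH, CF3CO2H, CH2Cl2, −40 °C
Reagents that add atoms: none
Why: Ionic hydrogenation of a lactol, in which acid ionises the anomeric hydroxyl and the silane delivers hydride to C6, the cold, anhydrous and non-basic medium being chosen to spare the silyl ether and the enolisable C2 centre.

Step 6
Reactants: 8 (2S)-2-[2-(TBSO)ethyl]-2H-pyran-3(6H)-one
Product: 9 (2S,3R)-2-[2-(TBSO)ethyl]-3,6-dihydro-2H-pyran-3-ol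
Conditions: NaBH4, CeCl3·7H2O, MeOH, −78 °C
Reagents that add atoms: none
Why: Luche reduction, in which 1,2-hydride addition occurs axially on the half-chair that keeps the C2 arm pseudo-equatorial and should therefore place the C3 hydroxyl trans to the arm (3R), the cis isomer being separable at this stage.

Step 7
Reactants: 9 (2S,3R)-2-[2-(TBSO)ethyl]-3,6-dihydro-2H-pyran-3-ol; 10 triethyl orthoacetate
Product: 12 ethyl 2-[(3S,6S)-6-[2-(TBSO)ethyl]-3,6-dihydro-2H-pyran-3-yl]acetate, via ketene acetal 11 (not isolated)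
Conditions: EtCO2H (cat.), neat in 10 (excess), 140 °C, EtOH distilled off
Reagents that add atoms: none
Why: Johnson–Claisen rearrangement, in which acid-catalysed exchange and loss of ethanol give ketene acetal 11 whose [3,3] shift is suprafacial, so the new C–C bond at C5 forms on the face that carried the C3 oxygen, trans to the C2 arm.

Step 8
Reactants: 12 ethyl 2-[(3S,6S)-6-[2-(TBSO)ethyl]-3,6-dihydro-2H-pyran-3-yl]acetate
Product: 13 ethyl 2-[(3R,6R)-6-[2-(TBSO)ethyl]oxan-3-yl]acetate
Conditions: H2 (1 atm), PtO2, EtOAc, 25 °C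
Reagents that add atoms: none
Why: Catalytic hydrogenation of the cis-disubstituted ring alkene, with PtO2 chosen over palladium to limit allylic C–O hydrogenolysis and double-bond migration, and with no stereocentre formed or touched.

Step 9
Reactants: 13 ethyl 2-[(3R,6R)-6-[2-(TBSO)ethyl]oxan-3-yl]acetate
Product: 14 2-[(3R,6R)-6-[2-(TBSO)ethyl]oxan-3-yl]ethan-1-ol
Conditions: LiAlH4, THF, 0 °C
Reagents that add atoms: none
Why: Aluminium hydride reduction of the ester to the primary alcohol, to which the silyl ether and the ring are inert.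

Step 10
Reactants: 14 2-[(3R,6R)-6-[2-(TBSO)ethyl]oxan-3-yl]ethan-1-ol
Product: 15 tert-butyl{2-[(2R,5R)-5-(2-iodoethyl)oxan-2-yl]ethoxy}dimethylsilane
Conditions: I2, PPh3, imidazole, CH2Cl2, 0 → 25 °C
Reagents that add atoms: iodine, II
Why: Appel-type iodination (Garegg–Samuelsson conditions), an SN2 displacement at the activated primary carbon in a buffered medium that the silyl ether tolerates.

Step 11
Reactants: 16 6-methylhept-5-en-2-one
Product: 18 6-methylhepta-1,5-dien-2-yl trifluoromethanesulfonate, via lithium enolate 17 (not isolated)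
Conditions: LiN(i-Pr)2, THF, −78 °C; then PhNTf2, −78 → 0 °C
Reagents that add atoms: N-phenylbis(trifluoromethanesulfonimide), O=S(=O)(N(c1ccccc1)S(=O)(=O)C(F)(F)F)C(F)(F)F
Why: Kinetic enol triflate formation, in which the hindered amide removes a methyl proton at −78 °C and the terminal enolate 17 is sulfonylated on oxygen.

Step 12
Reactants: 18 6-methylhepta-1,5-dien-2-yl trifluoromethanesulfonate; 19 pent-4-ynal
Product: 21 rac-10-methyl-6-methylideneundec-9-en-1-yn-5-ol, via alkenylchromium dichloride 20 (not isolated)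
Conditions: CrCl2 (4 equiv), NiCl2 (2 mol %), DMF, 25 °C
Reagents that add atoms: none
Why: Nozaki–Hiyama–Kishi coupling, in which nickel-catalysed activation of the triflate and transfer to chromium give 20, which adds chemoselectively to the aldehyde beside the terminal alkyne; the carbinol forms racemic and is corrected in steps 13 and 14.

Step 13
Reactants: 21 rac-10-methyl-6-methylideneundec-9-en-1-yn-5-ol
Product: 22 10-methyl-6-methylideneundec-9-en-1-yn-5-one
Conditions: Dess–Martin periodinane, NaHCO3, CH2Cl2, 0 °C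
Reagents that add atoms: none
Why: Dess–Martin oxidation of the secondary allylic alcohol to the α-methylene ketone under buffered conditions, the product being used at once.

Step 14
Reactants: 22 10-methyl-6-methylideneundec-9-en-1-yn-5-one
Product: 23 (5R)-10-methyl-6-methylideneundec-9-en-1-yn-5-ol
Conditions: (S)-2-methyl-CBS-oxazaborolidine (20 mol %), catecholborane, toluene, −78 °C
Reagents that add atoms: none
Why: Corey–Bakshi–Shibata reduction, in which the α-branched alkenyl group acts as the large substituent and the CH2 chain as the small one, so the (S)-oxazaborolidine should give the (R)-alcohol, while catecholborane at −78 °C spares the alkyne and the alkenes.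

Step 15
Reactants: 23 (5R)-10-methyl-6-methylideneundec-9-en-1-yn-5-ol
Product: 24 tert-butyldimethyl{[(5R)-10-methyl-6-methylideneundec-9-en-1-yn-5-yl]oxy}silane
Conditions: TBSOTf, 2,6-lutidine, CH2Cl2, −78 → 0 °C
Reagents that add atoms: tert-butyldimethylsilyl trifluoromethanesulfonate, CC(C)(C)[Si](C)(C)OS(=O)(=O)C(F)(F)F
Why: Silylation of the hindered secondary allylic alcohol with the silyl triflate, which touches no stereocentre.

Step 16
Reactants: 24 tert-butyldimethyl{[(5R)-10-methyl-6-methylideneundec-9-en-1-yn-5-yl]oxy}silane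
Product: 26 tert-butyl{[(1E,5R)-1-iodo-2,10-dimethyl-6-methylideneundeca-1,9-dien-5-yl]oxy}dimethylsilane, via alkenyldimethylalane 25 (not isolated)
Conditions: Me3Al, Cp2ZrCl2 (25 mol %), CH2Cl2, 0 → 25 °C; then I2, THF, −30 → 0 °C
Reagents that add atoms: trimethylaluminium, C[Al](C)C; iodine, II
Why: Negishi zirconium-catalysed carboalumination, a syn addition of methyl and aluminium across the terminal alkyne with aluminium on the terminal carbon, followed by iodinolysis with retention to give the (E)-iodoalkene, the other alkenes being inert.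

Step 17
Reactants: 15 tert-butyl{2-[(2R,5R)-5-(2-iodoethyl)oxan-2-yl]ethoxy}dimethylsilane; 26 tert-butyl{[(1E,5R)-1-iodo-2,10-dimethyl-6-methylideneundeca-1,9-dien-5-yl]oxy}dimethylsilane
Product: 29 tert-butyl{2-[(2R,5S)-5-[(3E,7R)-7-(TBSO)-4,12-dimethyl-8-methylidenetrideca-3,11-dien-1-yl]oxan-2-yl]ethoxy}dimethylsilane, via alkyllithium 27 (not isolated), via lithium methoxyborate 28 (not isolated)
Conditions: 15, t-BuLi (2.1 equiv), Et2O, −78 °C; B-methoxy-9-BBN, THF, −78 → 25 °C; then 26, Pd(dppf)Cl2 (5 mol %), AsPh3, K3PO4 (aq.), DMF, 25 °C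
Reagents that add atoms: none
Why: B-alkyl Suzuki–Miyaura coupling, in which lithium–iodine exchange and capture by the borinate give ate complex 28 that transfers its primary alkyl group to palladium for sp3–sp2 coupling with retention of the (E)-alkene geometry and no stereocentre involved.

Step 18
Reactants: 29 bis-silyl ether from step 17
Product: 30 2-[(2R,5S)-5-[(3E,7R)-7-(TBSO)-4,12-dimethyl-8-methylidenetrideca-3,11-dien-1-yl]oxan-2-yl]ethan-1-ol
Conditions: camphorsulfonic acid (10 mol %), MeOH/CH2Cl2 (1:1), 0 °C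
Reagents that add atoms: none
Why: Selective desilylation by acid-catalysed methanolysis, which should remove the unhindered primary silyl ether much faster than the hindered secondary allylic one.

Step 19
Reactants: 30 primary alcohol from step 18
Product: 31 2-[(2R,5S)-5-[(3E,7R)-7-(TBSO)-4,12-dimethyl-8-methylidenetrideca-3,11-dien-1-yl]oxan-2-yl]acetaldehyde
Conditions: Dess–Martin periodinane, NaHCO3, CH2Cl2, 0 → 25 °C
Reagents that add atoms: none
Why: Dess–Martin oxidation of the primary alcohol to the aldehyde under buffered, non-basic conditions that should avoid β-elimination of the ring oxygen.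

Step 20
Reactants: 31 aldehyde from step 19
Product: 33 2-[(2R,5S)-5-[(3E,7R)-7-(TBSO)-4,12-dimethyl-8-methylidenetrideca-3,11-dien-1-yl]oxan-2-yl]prop-2-enal, via Mannich base 32 (not isolated)
Conditions: CH2=NMe2 I (Eschenmoser's salt), Et3N, CH2Cl2, 25 °C
Reagents that add atoms: N,N-dimethylmethyleneiminium iodide, C=[N+](C)C.[I-]
Why: Mannich methylenation, in which the aldehyde enol attacks the iminium ion and β-amino aldehyde 32 loses dimethylamine to give the α-methylene aldehyde, with no bond to C2 broken.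

Step 21
Reactants: 33 enal from step 20
Product: 34 2-[(2R,5S)-5-[(3E,7R)-7-(TBSO)-4,12-dimethyl-8-methylidenetrideca-3,11-dien-1-yl]oxan-2-yl]prop-2-enoic acid
Conditions: NaClO2, NaH2PO4, 2-methylbut-2-ene, t-BuOH/H2O, 0 → 25 °C
Reagents that add atoms: sodium chlorite, [Na+].[O-]Cl=O
Why: Pinnick oxidation of the enal to the acrylic acid, with 2-methylbut-2-ene scavenging hypochlorous acid so that the three other alkenes are spared.

Step 22
Reactants: 34 silyl-protected acid from step 21
Product: 35 2-[(2R,5S)-5-[(3E,7R)-7-hydroxy-4,12-dimethyl-8-methylidenetrideca-3,11-dien-1-yl]oxan-2-yl]prop-2-enoic acid (target)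
Conditions: HF·pyridine, pyridine, THF, 0 → 25 °C
Reagents that add atoms: none
Why: Fluoride-driven desilylation of the secondary silyl ether, which frees the (R)-carbinol without affecting the acrylic acid or the alkenes.

Compound list
1 | ethyl 3-(furan-2-yl)-3-oxopropanoate | CCOC(=O)CC(=O)c1ccco1 | starting material
2 | ethyl (3S)-3-(furan-2-yl)-3-hydroxypropanoate | CCOC(=O)C[C@H](O)c1ccco1 | intermediate
3 | (1S)-1-(furan-2-yl)propane-1,3-diol | OCC[C@H](O)c1ccco1 | intermediate
4 | (1S)-3-[(tert-butyldimethylsilyl)oxy]-1-(furan-2-yl)propan-1-ol | CC(C)(C)[Si](C)(C)OCC[C@H](O)c1ccco1 | intermediate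
5 | (1S)-1-(5-bromo-2-hydroxy-2,5-dihydrofuran-2-yl)-3-[(tert-butyldimethylsilyl)oxy]propan-1-ol (ring centres unassigned) | OC1(C=CC(Br)O1)[C@@H](O)CCO[Si](C)(C)C(C)(C)C | intermediate (not isolated)
6 | (2Z,5S)-7-[(tert-butyldimethylsilyl)oxy]-5-hydroxy-4-oxohept-2-enal | O=C/C=C\C(=O)[C@@H](O)CCO[Si](C)(C)C(C)(C)C | intermediate (not isolated)
7 | (2S)-2-{2-[(tert-butyldimethylsilyl)oxy]ethyl}-6-hydroxy-2H-pyran-3(6H)-one (C6 anomers) | OC1C=CC(=O)[C@H](CCO[Si](C)(C)C(C)(C)C)O1 | intermediate
8 | (2S)-2-{2-[(tert-butyldimethylsilyl)oxy]ethyl}-2H-pyran-3(6H)-one | C1C=CC(=O)[C@H](CCO[Si](C)(C)C(C)(C)C)O1 | intermediate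
9 | (2S,3R)-2-{2-[(tert-butyldimethylsilyl)oxy]ethyl}-3,6-dihydro-2H-pyran-3-ol | C1C=C[C@@H](O)[C@H](CCO[Si](C)(C)C(C)(C)C)O1 | intermediate
10 | triethyl orthoacetate (1,1,1-triethoxyethane) | CC(OCC)(OCC)OCC | starting material
11 | (2S,3R)-2-{2-[(tert-butyldimethylsilyl)oxy]ethyl}-3-[(1-ethoxyethenyl)oxy]-3,6-dihydro-2H-pyran | C1C=C[C@@H](OC(=C)OCC)[C@H](CCO[Si](C)(C)C(C)(C)C)O1 | intermediate (not isolated)
12 | ethyl 2-[(3S,6S)-6-{2-[(tert-butyldimethylsilyl)oxy]ethyl}-3,6-dihydro-2H-pyran-3-yl]acetate | CCOC(=O)C[C@@H]1CO[C@@H](CCO[Si](C)(C)C(C)(C)C)C=C1 | intermediate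
13 | ethyl 2-[(3R,6R)-6-{2-[(tert-butyldimethylsilyl)oxy]ethyl}oxan-3-yl]acetate | CCOC(=O)C[C@@H]1CO[C@@H](CCO[Si](C)(C)C(C)(C)C)CC1 | intermediate
14 | 2-[(3R,6R)-6-{2-[(tert-butyldimethylsilyl)oxy]ethyl}oxan-3-yl]ethan-1-ol | OCC[C@@H]1CO[C@@H](CCO[Si](C)(C)C(C)(C)C)CC1 | intermediate
15 | tert-butyl{2-[(2R,5R)-5-(2-iodoethyl)oxan-2-yl]ethoxy}dimethylsilane | ICC[C@@H]1CO[C@@H](CCO[Si](C)(C)C(C)(C)C)CC1 | intermediate
16 | 6-methylhept-5-en-2-one | CC(=O)CCC=C(C)C | starting material
17 | lithium 6-methylhepta-1,5-dien-2-olate | [Li+].C=C([O-])CCC=C(C)C | intermediate (not isolated)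
18 | 6-methylhepta-1,5-dien-2-yl trifluoromethanesulfonate | C=C(CCC=C(C)C)OS(=O)(=O)C(F)(F)F | intermediate
19 | pent-4-ynal | C#CCCC=O | starting material
20 | dichloro(6-methylhepta-1,5-dien-2-yl)chromium | C=C(CCC=C(C)C)[Cr](Cl)Cl | intermediate (not isolated)
21 | rac-10-methyl-6-methylideneundec-9-en-1-yn-5-ol | C=C(CCC=C(C)C)C(O)CCC#C | intermediate
22 | 10-methyl-6-methylideneundec-9-en-1-yn-5-one | C=C(CCC=C(C)C)C(=O)CCC#C | intermediate
23 | (5R)-10-methyl-6-methylideneundec-9-en-1-yn-5-ol | C=C(CCC=C(C)C)[C@H](O)CCC#C | intermediate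
24 | tert-butyldimethyl{[(5R)-10-methyl-6-methylideneundec-9-en-1-yn-5-yl]oxy}silane | C=C(CCC=C(C)C)[C@H](O[Si](C)(C)C(C)(C)C)CCC#C | intermediate
25 | {(1E,5R)-5-[(tert-butyldimethylsilyl)oxy]-2,10-dimethyl-6-methylideneundeca-1,9-dien-1-yl}dimethylalumane | C=C(CCC=C(C)C)[C@H](O[Si](C)(C)C(C)(C)C)CC/C(C)=C/[Al](C)C | intermediate (not isolated)
26 | tert-butyl{[(1E,5R)-1-iodo-2,10-dimethyl-6-methylideneundeca-1,9-dien-5-yl]oxy}dimethylsilane | C=C(CCC=C(C)C)[C@H](O[Si](C)(C)C(C)(C)C)CC/C(C)=C/I | intermediate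
27 | {2-[(3S,6R)-6-{2-[(tert-butyldimethylsilyl)oxy]ethyl}oxan-3-yl]ethyl}lithium | [Li]CC[C@@H]1CO[C@@H](CCO[Si](C)(C)C(C)(C)C)CC1 | intermediate (not isolated)
28 | lithium 9-{2-[(3S,6R)-6-{2-[(tert-butyldimethylsilyl)oxy]ethyl}oxan-3-yl]ethyl}-9-methoxy-9-boranuidabicyclo[3.3.1]nonane | [Li+].CO[B-]1(CC[C@@H]2CO[C@@H](CCO[Si](C)(C)C(C)(C)C)CC2)C2CCCC1CCC2 | intermediate (not isolated)
29 | tert-butyl{2-[(2R,5S)-5-[(3E,7R)-7-[(tert-butyldimethylsilyl)oxy]-4,12-dimethyl-8-methylidenetrideca-3,11-dien-1-yl]oxan-2-yl]ethoxy}dimethylsilane | C=C(CCC=C(C)C)[C@H](O[Si](C)(C)C(C)(C)C)CC/C(C)=C/CC[C@@H]1CO[C@@H](CCO[Si](C)(C)C(C)(C)C)CC1 | intermediate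
30 | 2-[(2R,5S)-5-[(3E,7R)-7-[(tert-butyldimethylsilyl)oxy]-4,12-dimethyl-8-methylidenetrideca-3,11-dien-1-yl]oxan-2-yl]ethan-1-ol | C=C(CCC=C(C)C)[C@H](O[Si](C)(C)C(C)(C)C)CC/C(C)=C/CC[C@@H]1CO[C@@H](CCO)CC1 | intermediate
31 | 2-[(2R,5S)-5-[(3E,7R)-7-[(tert-butyldimethylsilyl)oxy]-4,12-dimethyl-8-methylidenetrideca-3,11-dien-1-yl]oxan-2-yl]acetaldehyde | C=C(CCC=C(C)C)[C@H](O[Si](C)(C)C(C)(C)C)CC/C(C)=C/CC[C@@H]1CO[C@@H](CC=O)CC1 | intermediate
32 | 3-(dimethylamino)-2-[(2R,5S)-5-[(3E,7R)-7-[(tert-butyldimethylsilyl)oxy]-4,12-dimethyl-8-methylidenetrideca-3,11-dien-1-yl]oxan-2-yl]propanal (epimers at the α-carbon) | C=C(CCC=C(C)C)[C@H](O[Si](C)(C)C(C)(C)C)CC/C(C)=C/CC[C@@H]1CO[C@@H](C(CN(C)C)C=O)CC1 | intermediate (not isolated)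
33 | 2-[(2R,5S)-5-[(3E,7R)-7-[(tert-butyldimethylsilyl)oxy]-4,12-dimethyl-8-methylidenetrideca-3,11-dien-1-yl]oxan-2-yl]prop-2-enal | C=C(CCC=C(C)C)[C@H](O[Si](C)(C)C(C)(C)C)CC/C(C)=C/CC[C@@H]1CO[C@@H](C(=C)C=O)CC1 | intermediate
34 | 2-[(2R,5S)-5-[(3E,7R)-7-[(tert-butyldimethylsilyl)oxy]-4,12-dimethyl-8-methylidenetrideca-3,11-dien-1-yl]oxan-2-yl]prop-2-enoic acid | C=C(CCC=C(C)C)[C@H](O[Si](C)(C)C(C)(C)C)CC/C(C)=C/CC[C@@H]1CO[C@@H](C(=C)C(=O)O)CC1 | intermediate
35 | 2-[(2R,5S)-5-[(3E,7R)-7-hydroxy-4,12-dimethyl-8-methylidenetrideca-3,11-dien-1-yl]oxan-2-yl]prop-2-enoic acid | C=C(CCC=C(C)C)[C@H](O)CC/C(C)=C/CC[C@H]1CC[C@H](C(=C)C(=O)O)OC1 | target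

Total step count: 22 (steps 1–10 on the oxane line, steps 11–16 for the vinyl iodide, steps 17–22 after the union).
Longest linear sequence: 16 steps (steps 1–10, then 17–22).

Steps most likely to fail

Step 5. The risk is acid-induced loss of the primary silyl ether, followed by internal acetal formation, or enolisation at C2 while the lactol is ionised. The fallback removes the anomeric oxygen only after the ketone has been reduced. It sets out from 7: acetylation of the anomeric hydroxyl (Ac2O, pyridine, DMAP, 0 °C) should give the anomeric acetate F1. Luche reduction (NaBH4, CeCl3·7H2O, MeOH, −78 °C) should then give the trans allylic alcohol F2. A Ferrier-type silane reduction of the allylic anomeric acetate (Et3SiH, BF3·OEt2, CH2Cl2, −78 °C) delivers hydride to C6 and comes back to the route at 9. No enolisable ketone is present during the acid step, and the better leaving group allows colder ionisation.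

Step 7. The risk is ionisation or elimination of the allylic alcohol under hot acid, thermal loss of the silyl ether, or a slow shift from a pseudo-equatorial C–O bond. The fallback is an Ireland–Claisen rearrangement under basic, low-temperature conditions. It sets out from 9: acetylation (Ac2O, pyridine, DMAP) should give the allylic acetate F3. Enolisation and silylation (LiN(i-Pr)2, Me3SiCl, THF, −78 °C) should give the silyl ketene acetal F4, which on warming to 25 °C rearranges suprafacially to the trimethylsilyl ester F5. Aqueous work-up frees the acid F6, and esterification (EtI, K2CO3, DMF) comes back to the route at 12.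

Step 17. The risk is incomplete lithium–iodine exchange, quenching of the alkyllithium before boron capture, or β-hydride elimination at palladium. The fallback is a Negishi coupling through a less basic organometallic. It sets out from 15: zinc insertion (Zn dust activated with 1,2-dibromoethane and Me3SiCl, LiCl, THF, 40 °C) should give the alkylzinc iodide F7. Coupling of F7 with 26 under Pd(PPh3)4 (zerovalent palladium) in THF/DMA at 25 °C comes back to the route at 29.

Further compounds
F1 | step 5 | (6S)-6-{2-[(tert-butyldimethylsilyl)oxy]ethyl}-5-oxo-5,6-dihydro-2H-pyran-2-yl acetate (anomers) | CC(=O)OC1C=CC(=O)[C@H](CCO[Si](C)(C)C(C)(C)C)O1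
F2 | step 5 | (5R,6S)-6-{2-[(tert-butyldimethylsilyl)oxy]ethyl}-5-hydroxy-5,6-dihydro-2H-pyran-2-yl acetate (anomers) | CC(=O)OC1C=C[C@@H](O)[C@H](CCO[Si](C)(C)C(C)(C)C)O1
F3 | step 7 | (2S,3R)-2-{2-[(tert-butyldimethylsilyl)oxy]ethyl}-3,6-dihydro-2H-pyran-3-yl acetate | C1C=C[C@@H](OC(C)=O)[C@H](CCO[Si](C)(C)C(C)(C)C)O1
F4 | step 7 | (2S,3R)-2-{2-[(tert-butyldimethylsilyl)oxy]ethyl}-3-({1-[(trimethylsilyl)oxy]ethenyl}oxy)-3,6-dihydro-2H-pyran | C1C=C[C@@H](OC(=C)O[Si](C)(C)C)[C@H](CCO[Si](C)(C)C(C)(C)C)O1
F5 | step 7 | trimethylsilyl 2-[(3S,6S)-6-{2-[(tert-butyldimethylsilyl)oxy]ethyl}-3,6-dihydro-2H-pyran-3-yl]acetate | C[Si](C)(C)OC(=O)C[C@@H]1CO[C@@H](CCO[Si](C)(C)C(C)(C)C)C=C1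
F6 | step 7 | 2-[(3S,6S)-6-{2-[(tert-butyldimethylsilyl)oxy]ethyl}-3,6-dihydro-2H-pyran-3-yl]acetic acid | OC(=O)C[C@@H]1CO[C@@H](CCO[Si](C)(C)C(C)(C)C)C=C1
F7 | step 17 | {2-[(3R,6R)-6-{2-[(tert-butyldimethylsilyl)oxy]ethyl}oxan-3-yl]ethyl}zinc iodide | I[Zn]CC[C@@H]1CO[C@@H](CCO[Si](C)(C)C(C)(C)C)CC1
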